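The data stem from a simulated flask with constants of no real substance; noise was put on by code.

A ratio carries this flask: at 15.0 h the oak run holds 0.591 parts of target per part of starting material, and this r, target over starting material at one moment, answers the questions below.

the same everywhere: starting material 0.15 M

| charge | coupling partner | second substrate | third substrate | remark | time |
|---|---|---|---|---|---|
| oak | 0.15 M | 0.075 M | 0.19 M | run made earlier |  |
| larch | 0.15 M | 0.075 M | 0.28 M | run made earlier |  |
| dusk | 0.150 M | 0.0750 M | 0.150 M |  | 20 h |
| autumn | 0.150 M | 0.0750 M | 0.200 M |  | 20 h |
| winter | 0.150 M | 0.0750 M | 0.250 M |  | 20 h |

| run | time / h | starting material / % | target / % |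
|---|---|---|---|
| oak | 1.00 | 90.2 | 10.6 |
| oak | 2.50 | 82.1 | 19.5 |
| oak | 6.00 | 68.6 | 31.2 |
| oak | 15.0 | 62.9 | 37.2 |
| larch | 1.00 | 92.0 | 9.6 |
| larch | 2.50 | 78.3 | 20.7 |
| larch | 6.00 | 69.9 | 30.5 |
| larch | 15.0 | 66.7 | 34.3 |

(scatter of a reading: 1 percentage point)

- which of these there is most of at the end, counted by the starting material in it, dusk (target / starting material)
- which of these there is most of at the end, counted by the starting material in it, autumn (target / starting material)
- which of these there is most of at the end, counted by the starting material in it, winter (target / starting material)
- amount of the one of these that there is most of at the end, in percent of the starting material charged, dusk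
- amount of the one of these that there is most of at the end, in percent of the starting material charged, autumn
- amount of the one of these that there is most of at the end, in percent of the starting material charged, winter



The two amounts add up to 100% in the oak run and 101% in the larch run, so starting material is 1/(1+r) of the charge, and target leads where r passes one. The larch run, with more third substrate, reads r = 0.514 at its last point, lower than the oak run, though each reading carries a scatter of 1 percentage point.

In the oak run r reads 0.455 at 6.00 h, lower than at its last reading. But target gained 6 points over the last 9.00 h, less than the 13 points that r = one needs in the further 5.00 h. So starting material should stay ahead in dusk, autumn and winter. A straight line through the two readings of r against third substrate, with the later drift left aside, gives r = 0.626 for dusk and 0.540 for winter, hence starting material near 61.5% and 64.9%.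

The forecast names starting material at 61.5% for dusk, 63% for autumn and 64.5% for winter, holding that “Something stops the reaction”. Its winter value is lower than the line's.

    starting material + coupling partner ⇌ target (K = 20.0 M⁻¹, k = 0.770 M⁻¹ h⁻¹)
    second substrate + coupling partner → second product (k = 0.0450 M⁻¹ h⁻¹)
    third substrate + coupling partner → third product (k = 0.260 M⁻¹ h⁻¹)
    coupling partner ⇌ dormant form (K = 2.20, k = 0.0240 h⁻¹)

The flasks give starting material at 61.6% for dusk, 63.9% for autumn and 66.1% for winter. Winter keeps 12.7% of its coupling partner free at the end, and its r is 0.514. The same winter flask charged with 0.60 M of coupling partner reaches r = 3.76, past one, with target at 79.0%.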